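**Retrosynthetic overview**

1. Target 15 ← desilylation of 14 ← para-Claisen–Cope relay of the prenyl group O5 → C6 → C8 on ring A of flavanone 11.
2. 11 is cut at C2–C1′, the bond joining ring C to ring B. It is formed by enantioselective dearomative 1,4-arylation of the flat γ-pyranone ring C (O1–C2=C3–C4=O) of chromone 4 with boronic acid 10, which sets C2, the only stereocentre.
3. 4 ← commercial 5,7-dihydroxychromone by 7-O-silylation and 5-O-prenylation. The prenyl ether caps O5 in the key step and is the latent C8 prenyl group.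
4. 10 ← 5-bromo-2-methoxybenzyl bromide + methallylmagnesium chloride (3-methylbut-3-enyl chain), then Br/Li/B exchange.
5. No ring is closed in the route: rings A, B and C are bought intact, and ring C is dearomatized, not built.

Key step: step 5

Assumptions and remarks: compounds 1, 3, 5, 6 and both antipodes of Ph-bod* [2,5-diphenylbicyclo[2.2.2]octa-2,5-diene] are taken as commercial. Catalyst-bound species of the catalytic cycle in step 5 are described in the Why line and are not numbered. The sense of induction in step 5 is predicted by analogy with cyclic enones and should be confirmed on a model chromone; the antipodal ligand is used if the sense is reversed.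

**Step 1**
Reactants: 1 5,7-dihydroxy-4H-chromen-4-one
Product: 2 5-hydroxy-7-[(triisopropylsilyl)oxy]-4H-chromen-4-one
Conditions: TIPSCl (1.05 equiv), imidazole (2 equiv), DMF, 0 °C → rt
Reagents that add atoms: triisopropylsilyl chloride, CC(C)[Si](Cl)(C(C)C)C(C)C
Why: Regioselective O-silylation; the acidic, unhindered 7-OH should react, while the 5-OH is held in the hydrogen bond to C4=O and stays free.

**Step 2**
Reactants: 2 5-hydroxy-7-[(triisopropylsilyl)oxy]-4H-chromen-4-one; 3 3-methylbut-2-en-1-ol (prenol)
Product: 4 5-[(3-methylbut-2-en-1-yl)oxy]-7-[(triisopropylsilyl)oxy]-4H-chromen-4-one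
Conditions: PPh3, DIAD, THF, 0 °C → rt
Reagents that add atoms: none
Why: Mitsunobu etherification, the standard way to alkylate a chelated peri-hydroxyl under neutral conditions that leave the aryl silyl ether intact; attack at the primary carbon of the oxyphosphonium should give the linear prenyl ether.

**Step 3**
Reactants: 5 4-bromo-2-(bromomethyl)-1-methoxybenzene (5-bromo-2-methoxybenzyl bromide); 6 (2-methylallyl)magnesium chloride
Product: 7 4-bromo-1-methoxy-2-(3-methylbut-3-en-1-yl)benzene
Conditions: 6 (1.3 equiv, THF solution), THF, 0 °C → rt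
Reagents that add atoms: none
Why: Substitution of a benzylic bromide by an allylic Grignard reagent; the methallyl unit is symmetric, so SN2 and SN2′ give the same product, and the aryl bromide does not react at this temperature.

**Step 4**
Reactants: 7 4-bromo-1-methoxy-2-(3-methylbut-3-en-1-yl)benzene
Product: 10 [4-methoxy-3-(3-methylbut-3-en-1-yl)phenyl]boronic acid, via aryllithium 8 (not isolated), via lithium aryltriisopropoxyborate 9 (not isolated)
Conditions: n-BuLi, THF, −78 °C; B(OiPr)3, −78 °C → rt; 1 M HCl to pH 5, 0 °C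
Reagents that add atoms: triisopropyl borate, CC(C)OB(OC(C)C)OC(C)C; water, O
Why: Bromine–lithium exchange followed by borate trapping and mild hydrolysis is routine for electron-rich aryl bromides, and the brief cold, weakly acidic work-up should spare the 1,1-disubstituted alkene.

**Step 5**
Reactants: 4 5-[(3-methylbut-2-en-1-yl)oxy]-7-[(triisopropylsilyl)oxy]-4H-chromen-4-one; 10 [4-methoxy-3-(3-methylbut-3-en-1-yl)phenyl]boronic acid
Product: 11 (2S)-2-[4-methoxy-3-(3-methylbut-3-en-1-yl)phenyl]-5-[(3-methylbut-2-en-1-yl)oxy]-7-[(triisopropylsilyl)oxy]chroman-4-one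
Conditions: 10 (2.5 equiv), [RhCl(C2H4)2]2 (2.5 mol %), (S,S)-Ph-bod* (5.5 mol %), aq KOH (10 mol %), dioxane/H2O 10:1, 40 °C
Reagents that add atoms: none
Why: Boron-to-rhodium transmetalation gives an aryl–Rh(I)(diene) species, the chromone C2=C3 bond inserts into the Rh–aryl bond to form C2–C1′ and an oxa-π-allyl rhodium, and water protonates C3 and regenerates Rh–OH. The closest known reaction type is the rhodium/chiral diene-catalysed asymmetric 1,4-addition of arylboronic acids to chromones (Hayashi–Miyaura reaction). No ring is closed; the step dearomatizes the γ-pyranone ring C and turns planar C2 into the sp3 stereocentre while joining the two complete halves of the molecule. C2 is set by catalyst control: the C2-symmetric (S,S)-diene is expected, by extension of the model for cyclic enones, to deliver the aryl group to the Re face of C2 (O1 > C3 > H) and so give 2S. The step needs chemoselectivity for the enone over the prenyl ether and the 1,1-disubstituted alkene, which should hold because unactivated alkenes do not insert into aryl–rhodium bonds. It also needs the product not to undergo retro-oxa-Michael opening, which is countered by capping both phenolic oxygens, using only catalytic base buffered by excess boronic acid, and working at low temperature.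

**Step 6**
Reactants: 11 (2S)-2-[4-methoxy-3-(3-methylbut-3-en-1-yl)phenyl]-5-[(3-methylbut-2-en-1-yl)oxy]-7-[(triisopropylsilyl)oxy]chroman-4-one
Product: 14 (2S)-5-hydroxy-2-[4-methoxy-3-(3-methylbut-3-en-1-yl)phenyl]-8-(3-methylbut-2-en-1-yl)-7-[(triisopropylsilyl)oxy]chroman-4-one, via 6-(1,1-dimethylallyl) dienone 12 (not isolated), via 8-prenyl dienone 13 (not isolated)
Conditions: Eu(fod)3 (10 mol %), NaHCO3, PhCl, 85 °C
Reagents that add atoms: none
Why: Europium(III)-catalysed para-Claisen–Cope rearrangement of a 5-O-prenyl flavanone: the aromatic Claisen shift takes the allyl unit (inverted) from O5 to C6, a Cope shift takes it (inverted again, hence linear prenyl) to C8, and tautomerization gives the chelated 5-OH; the 7-O-silyl group blocks phenol participation and C2 is not involved.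

**Step 7**
Reactants: 14 (2S)-5-hydroxy-2-[4-methoxy-3-(3-methylbut-3-en-1-yl)phenyl]-8-(3-methylbut-2-en-1-yl)-7-[(triisopropylsilyl)oxy]chroman-4-one
Product: 15 (2S)-5,7-dihydroxy-2-[4-methoxy-3-(3-methylbut-3-en-1-yl)phenyl]-8-(3-methylbut-2-en-1-yl)chroman-4-one
Conditions: TBAF (1.1 equiv), AcOH (1.2 equiv), THF, 0 °C
Reagents that add atoms: none
Why: Fluoride cleavage of the aryl silyl ether buffered with acetic acid should avoid both acid (alkene isomerization, prenyl/7-OH chroman formation) and free phenoxide base (retro-oxa-Michael racemization at C2).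

**Compound list**

1 | 5,7-dihydroxy-4H-chromen-4-one | O=c1ccoc2cc(O)cc(O)c12 | starting material
2 | 5-hydroxy-7-[(triisopropylsilyl)oxy]-4H-chromen-4-one | O=c1ccoc2cc(O[Si](C(C)C)(C(C)C)C(C)C)cc(O)c12 | intermediate
3 | 3-methylbut-2-en-1-ol (prenol) | CC(C)=CCO | starting material
4 | 5-[(3-methylbut-2-en-1-yl)oxy]-7-[(triisopropylsilyl)oxy]-4H-chromen-4-one | O=c1ccoc2cc(O[Si](C(C)C)(C(C)C)C(C)C)cc(OCC=C(C)C)c12 | intermediate
5 | 4-bromo-2-(bromomethyl)-1-methoxybenzene | COc1ccc(Br)cc1CBr | starting material
6 | (2-methylallyl)magnesium chloride | C=C(C)C[Mg]Cl | starting material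
7 | 4-bromo-1-methoxy-2-(3-methylbut-3-en-1-yl)benzene | C=C(C)CCc1cc(Br)ccc1OC | intermediate
8 | [4-methoxy-3-(3-methylbut-3-en-1-yl)phenyl]lithium (not isolated) | [Li]c1ccc(OC)c(CCC(C)=C)c1 | intermediate
9 | lithium [4-methoxy-3-(3-methylbut-3-en-1-yl)phenyl]triisopropoxyborate (not isolated) | [Li+].CC(C)O[B-](OC(C)C)(OC(C)C)c1ccc(OC)c(CCC(C)=C)c1 | intermediate
10 | [4-methoxy-3-(3-methylbut-3-en-1-yl)phenyl]boronic acid | C=C(C)CCc1cc(B(O)O)ccc1OC | intermediate
11 | (2S)-2-[4-methoxy-3-(3-methylbut-3-en-1-yl)phenyl]-5-[(3-methylbut-2-en-1-yl)oxy]-7-[(triisopropylsilyl)oxy]chroman-4-one | C=C(C)CCc1cc([C@@H]2CC(=O)c3c(OCC=C(C)C)cc(O[Si](C(C)C)(C(C)C)C(C)C)cc3O2)ccc1OC | intermediate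
12 | (2S)-2-aryl-6-(2-methylbut-3-en-2-yl)-7-[(triisopropylsilyl)oxy]-2,3-dihydro-4H-chromene-4,5(6H)-dione, aryl = 4-methoxy-3-(3-methylbut-3-en-1-yl)phenyl, C6 unassigned (not isolated) | C=CC(C)(C)C1C(=O)C2=C(C=C1O[Si](C(C)C)(C(C)C)C(C)C)O[C@H](c1ccc(OC)c(CCC(C)=C)c1)CC2=O | intermediate
13 | (2S)-2-aryl-8-(3-methylbut-2-en-1-yl)-7-[(triisopropylsilyl)oxy]-2,3-dihydro-4H-chromene-4,5(8H)-dione, same aryl, C8 unassigned (not isolated) | CC(C)=CCC1C(O[Si](C(C)C)(C(C)C)C(C)C)=CC(=O)C2=C1O[C@H](c1ccc(OC)c(CCC(C)=C)c1)CC2=O | intermediate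
14 | (2S)-5-hydroxy-2-[4-methoxy-3-(3-methylbut-3-en-1-yl)phenyl]-8-(3-methylbut-2-en-1-yl)-7-[(triisopropylsilyl)oxy]chroman-4-one | C=C(C)CCc1cc([C@@H]2CC(=O)c3c(O)cc(O[Si](C(C)C)(C(C)C)C(C)C)c(CC=C(C)C)c3O2)ccc1OC | intermediate
15 | (2S)-5,7-dihydroxy-2-[4-methoxy-3-(3-methylbut-3-en-1-yl)phenyl]-8-(3-methylbut-2-en-1-yl)chroman-4-one | C=C(C)CCc1cc([C@@H]2CC(=O)c3c(O)cc(O)c(CC=C(C)C)c3O2)ccc1OC | target

**Step count**

Total steps: 7. Longest linear sequence: 5 (steps 1, 2, 5, 6, 7; the aryl branch, steps 3, 4, 5, 6, 7, is equally long).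

**Steps most likely to fail**

Step 5. The doubly oxygen-donor-substituted chromone may insert slowly, so protodeboronation of the electron-rich boronic acid could outrun arylation. Base-mediated ring opening of the product could erode the enantiomeric purity, and the facial selectivity could be low. Fallback (stereocontrol by resolution instead of catalyst control), setting out from 4 and 10 and returning at 11: the arylation is run with the most active achiral catalyst ([Rh(OH)(cod)]2, dioxane/H2O, 60 °C), which should give racemic 2-[4-methoxy-3-(3-methylbut-3-en-1-yl)phenyl]-5-[(3-methylbut-2-en-1-yl)oxy]-7-[(triisopropylsilyl)oxy]chroman-4-one F1. The racemate is then subjected to kinetic resolution by asymmetric transfer hydrogenation (RuCl[(R,R)-TsDPEN](p-cymene), HCO2H/Et3N, rt, about half conversion). By the usual aryl ketone model this should reduce the (2R)-ketone to the cis-alcohol (2R,4R)-2-[4-methoxy-3-(3-methylbut-3-en-1-yl)phenyl]-5-[(3-methylbut-2-en-1-yl)oxy]-7-[(triisopropylsilyl)oxy]chroman-4-ol F2 and leave the (2S)-ketone 11, which is separated by chromatography and carried into step 6. The fallback gives at most half of the material.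

Step 6. The sequence may stop after the first shift through aromatization of the C6 dienone, giving the 6-(1,1-dimethylallyl) isomer. The allyl group may drift by ionization, or the C2 configuration may be partly lost through Lewis-acid-assisted ring opening once the 5-OH chelate has formed. Fallback (rearrangement moved ahead of the stereocentre), setting out from 4 and returning at 15: the Claisen–Cope rearrangement is run on the achiral chromone 4 (Eu(fod)3, PhCl, 85–110 °C, or thermally in N,N-diethylaniline), where forcing conditions cost no stereochemistry. This should give 5-hydroxy-8-(3-methylbut-2-en-1-yl)-7-[(triisopropylsilyl)oxy]-4H-chromen-4-one F3. The chelating 5-OH, which could bind rhodium like a β-diketonate, is capped (TBSOTf, 2,6-lutidine, CH2Cl2, 0 °C) to give 5-[(tert-butyldimethylsilyl)oxy]-8-(3-methylbut-2-en-1-yl)-7-[(triisopropylsilyl)oxy]-4H-chromen-4-one F4. Rhodium/(S,S)-Ph-bod*-catalysed addition of 10 under the conditions of step 5 should give (2S)-5-[(tert-butyldimethylsilyl)oxy]-2-[4-methoxy-3-(3-methylbut-3-en-1-yl)phenyl]-8-(3-methylbut-2-en-1-yl)-7-[(triisopropylsilyl)oxy]chroman-4-one F5, and global desilylation (TBAF/AcOH, THF, 0 °C) gives 15.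

Step 2. Etherification of the hydrogen-bonded 5-OH may be incomplete, the phenoxide may attack the allylic oxyphosphonium at the tertiary carbon, or the basic betaine may strip the silyl group. Fallback (activation of the electrophile instead of the alcohol), setting out from 2 and returning at 4: neutral silver-assisted alkylation with prenyl bromide (Ag2O, 4 Å sieves, toluene, rt to 40 °C, dark) should give 4 directly; this fallback makes no compound outside the list (F0).

**Further compounds**

F1 | step 5 | rac-2-[4-methoxy-3-(3-methylbut-3-en-1-yl)phenyl]-5-[(3-methylbut-2-en-1-yl)oxy]-7-[(triisopropylsilyl)oxy]chroman-4-one | C=C(C)CCc1cc(C2CC(=O)c3c(OCC=C(C)C)cc(O[Si](C(C)C)(C(C)C)C(C)C)cc3O2)ccc1OC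
F2 | step 5 | (2R,4R)-2-[4-methoxy-3-(3-methylbut-3-en-1-yl)phenyl]-5-[(3-methylbut-2-en-1-yl)oxy]-7-[(triisopropylsilyl)oxy]chroman-4-ol | O[C@@H]1C[C@H](c2ccc(OC)c(CCC(C)=C)c2)Oc2cc(O[Si](C(C)C)(C(C)C)C(C)C)cc(OCC=C(C)C)c21
F3 | step 6 | 5-hydroxy-8-(3-methylbut-2-en-1-yl)-7-[(triisopropylsilyl)oxy]-4H-chromen-4-one | O=c1ccoc2c(CC=C(C)C)c(O[Si](C(C)C)(C(C)C)C(C)C)cc(O)c12
F4 | step 6 | 5-[(tert-butyldimethylsilyl)oxy]-8-(3-methylbut-2-en-1-yl)-7-[(triisopropylsilyl)oxy]-4H-chromen-4-one | O=c1ccoc2c(CC=C(C)C)c(O[Si](C(C)C)(C(C)C)C(C)C)cc(O[Si](C)(C)C(C)(C)C)c12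
F5 | step 6 | (2S)-5-[(tert-butyldimethylsilyl)oxy]-2-[4-methoxy-3-(3-methylbut-3-en-1-yl)phenyl]-8-(3-methylbut-2-en-1-yl)-7-[(triisopropylsilyl)oxy]chroman-4-one | C=C(C)CCc1cc([C@@H]2CC(=O)c3c(O[Si](C)(C)C(C)(C)C)cc(O[Si](C(C)C)(C(C)C)C(C)C)c(CC=C(C)C)c3O2)ccc1OC
F0 | step 2 | none | none
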